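**Strategy.** The tetrahydrofuran ring of the cis-fused furo[3,2-b]pyran (O1, C2, C3, C3a, C7a) is read as the Baeyer–Villiger homologue of a cyclobutanone: the enol-ether carbon C2 is a masked lactone carbonyl and C3–C3a a former vinyl ether. An intramolecular [2+2] cycloaddition of an acyclic aldoketene onto its own vinyl ether, generated from (R)-5-(ethenyloxy)hexanoic acid and steered by the C5 methyl stereocentre, therefore forms the C2–C3 and C3a–C7a bonds and both rings at once. Oxygen insertion gives the bicyclic lactone, which is condensed with a tricyclic lactone; ozonolysis of the latter's enol ether finally expands it to the ten-membered keto-lactone.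

Key step: step 5

Remark on the chemistry: stereocentres that are destroyed later (the alkylated carbon in 20 and 21, the lactol centres in 24, the peroxide-bearing carbons in 26) are carried as mixtures and are left open in the SMILES.

**Step 1**
Reactants: 1 (R)-2-methyloxirane; 2 ethyl propiolate
Product: 4 ethyl (R)-5-hydroxyhex-2-ynoate, via lithium acetylide 3 (not isolated)
Conditions: n-BuLi, THF, −78 °C; BF3·OEt2; then 1, −78 °C; aq NH4Cl
Reagents that add atoms: none
Why: Yamaguchi–Hirao alkynylation, in which the BF3-activated epoxide is opened by SN2 attack at its CH2 terminus, so the (R) carbinol centre is not touched.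

**Step 2**
Reactants: 4 ethyl (R)-5-hydroxyhex-2-ynoate
Product: 5 ethyl (R)-5-hydroxyhexanoate
Conditions: H2 (1 atm), 10% Pd/C, EtOAc, rt
Reagents that add atoms: none
Why: Catalytic hydrogenation should saturate the ynoate completely under neutral conditions, which keeps the δ-hydroxy ester from lactonising and leaves the stereocentre alone.

**Step 3**
Reactants: 5 ethyl (R)-5-hydroxyhexanoate
Product: 6 ethyl (R)-5-(ethenyloxy)hexanoate
Conditions: ethyl vinyl ether (solvent), Hg(OAc)2 (10 mol %), 35 °C; Et3N quench
Reagents that add atoms: ethyl vinyl ether, C=COCC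
Why: Hg(OAc)2-catalysed transfer vinylation (transetherification by oxymercuration–deoxymercuration) should convert the secondary alcohol into its vinyl ether at a temperature too low for lactonisation, with the C–O bond of the stereocentre intact.

**Step 4**
Reactants: 6 ethyl (R)-5-(ethenyloxy)hexanoate
Product: 7 (R)-5-(ethenyloxy)hexanoic acid
Conditions: LiOH·H2O, THF/H2O, 0 °C to rt; cold 1 M HCl to pH 4–5, rapid extraction, used at once
Reagents that add atoms: lithium hydroxide, [Li+].[OH-]
Why: Saponification is compatible with the base-stable vinyl ether, and the brief, cold, weakly acidic work-up should avoid its hydrolysis.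

**Step 5**
Reactants: 7 (R)-5-(ethenyloxy)hexanoic acid
Product: 10 (1S,3R,6S)-3-methyl-2-oxabicyclo[4.2.0]octan-7-one, via acyloxypyridinium salt 8 (not isolated), via ketene 9 (not isolated)
Conditions: 2-chloro-1-methylpyridinium iodide (1.5 equiv), Et3N (4 equiv), MeCN, reflux; 7 added as its Et3N salt by syringe pump (final 5 mM)
Reagents that add atoms: none
Why: The acid is activated as its acyloxypyridinium salt and Et3N eliminates it to the aldoketene, whose electrophilic central carbon bonds to the nucleophilic terminal CH2 of the vinyl ether while its substituted carbon bonds to the oxygen-bearing internal carbon, in the concerted but asynchronous thermal manner of an intramolecular ketene–alkene [2+2] cycloaddition (closest known type: ketene plus enol ether giving 3-alkoxycyclobutanones). The cyclobutanone closes by this [2+2] event, and the tetrahydropyran closes with it in the 6-exo sense with respect to the vinyl ether C=C through a chair-like six-membered array. Both new bonds are delivered to one face of the alkene, so the ring fusion (C1, C6) is necessarily cis. Its absolute sense is set by the (R)-methyl centre, which should sit equatorial in the chair-like array with the vinyl ether extended (s-trans), placing the hydrogens at C1, C3 and C6 all cis. The step needs fused and not bridged regiochemistry, which the polarity of the vinyl ether and the tether through its internal carbon secure. It also needs ring closure to outrun ketene dimerisation, which slow addition at high dilution should secure.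

**Step 6**
Reactants: 10 (1S,3R,6S)-3-methyl-2-oxabicyclo[4.2.0]octan-7-one
Product: 11 (3aS,5R,7aS)-5-methylhexahydro-2H-furo[3,2-b]pyran-2-one
Conditions: mCPBA, NaHCO3, CH2Cl2, 0 °C
Reagents that add atoms: mCPBA, OOC(=O)c1cccc(Cl)c1
Why: Baeyer–Villiger oxidation of the strained cyclobutanone, in which the more substituted ring-fusion carbon (C6) should migrate with retention, so oxygen enters between C7 and C6 and the cis-fused γ-lactone results.

**Step 7**
Reactants: 12 tert-butyl 4-oxobutanoate; 13 but-3-en-2-one
Product: 14 tert-butyl (S)-3-formyl-6-oxoheptanoate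
Conditions: (S)-2-[methoxy(diphenyl)methyl]pyrrolidine (5 mol %), ethyl 3,4-dihydroxybenzoate (20 mol %), neat, 4 °C
Reagents that add atoms: none
Why: Enamine-catalysed Michael addition of the aldehyde to the enone, in which the diphenyl(methoxy)methyl group of the (S)-catalyst shields one face of the E-enamine and the (S) centre is expected.

**Step 8**
Reactants: 14 tert-butyl (S)-3-formyl-6-oxoheptanoate
Product: 15 tert-butyl (S)-2-(4-oxocyclohex-2-en-1-yl)acetate
Conditions: LiOH·H2O (0.3 equiv), iPrOH, rt
Reagents that add atoms: none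
Why: Intramolecular aldol condensation of the methyl ketone onto the aldehyde (six-membered ring, E1cB dehydration) should give the 4-substituted cyclohexenone with the stereocentre carried over as the γ-carbon and the tert-butyl ester intact.

**Step 9**
Reactants: 16 (R)-butane-1,3-diol
Product: 17 (R)-4-iodobutan-2-ol
Conditions: I2, PPh3, imidazole, CH2Cl2, 0 °C
Reagents that add atoms: iodine, II
Why: Appel-type iodination is selective for the primary hydroxyl, so the secondary carbinol centre keeps its (R) configuration.

**Step 10**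
Reactants: 17 (R)-4-iodobutan-2-ol
Product: 18 (R)-tert-butyl[(4-iodobutan-2-yl)oxy]dimethylsilane
Conditions: TBSCl, imidazole, DMF, rt
Reagents that add atoms: TBSCl, CC(C)(C)[Si](C)(C)Cl
Why: Standard silylation of the secondary alcohol, which does not involve the stereocentre.

**Step 11**
Reactants: 15 tert-butyl (S)-2-(4-oxocyclohex-2-en-1-yl)acetate; 18 (R)-tert-butyl[(4-iodobutan-2-yl)oxy]dimethylsilane
Product: 20 tert-butyl 2-[(1S,5RS)-5-{(3R)-3-[(tert-butyldimethylsilyl)oxy]butyl}-4-oxocyclohex-2-en-1-yl]acetate, via lithium dienolate 19 (not isolated)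
Conditions: LiN(iPr)2, THF, −78 °C; then 18, DMPU, −78 to −20 °C
Reagents that add atoms: none
Why: Kinetic α′-deprotonation of the enone (ketone α′-H more acidic than the ester α-H) gives the cross-conjugated enolate, which is alkylated by SN2 at the primary iodide; the new centre is inconsequential because it becomes sp2 in step 12.

**Step 12**
Reactants: 20 tert-butyl 2-[(1S,5RS)-5-{(3R)-3-[(tert-butyldimethylsilyl)oxy]butyl}-4-oxocyclohex-2-en-1-yl]acetate
Product: 22 (3aS,7R,9aS)-7-methyl-3,3a,4,5,6,7,9,9a-octahydro-2H-furo[3,2-g]chromen-2-one, via hydroxy keto lactone 21 (not isolated)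
Conditions: TFA/CH2Cl2/H2O (10:10:1), 0 °C to rt; evaporate; PPTS (10 mol %), toluene, 110 °C, Dean–Stark
Reagents that add atoms: none
Why: Acid removes the tert-butyl ester and the silyl ether, the free acid adds to the enone in an intramolecular oxa-Michael reaction (5-exo-trig) that can only deliver oxygen cis to the CH2 tether and so sets C9a from the existing C3a centre, and the δ-hydroxy ketone then cyclodehydrates to the more substituted, thermodynamic enol ether.

**Step 13**
Reactants: 22 (3aS,7R,9aS)-7-methyl-3,3a,4,5,6,7,9,9a-octahydro-2H-furo[3,2-g]chromen-2-one; 11 (3aS,5R,7aS)-5-methylhexahydro-2H-furo[3,2-b]pyran-2-one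
Product: 24 (3aS,7R,9aS)-3-[(3aS,5R,7aS)-2-hydroxy-5-methylhexahydro-2H-furo[3,2-b]pyran-2-yl]-7-methyl-3,3a,4,5,6,7,9,9a-octahydro-2H-furo[3,2-g]chromen-2-one (lactol, mixture at the two new centres), via lithium lactone enolate 23 (not isolated)
Conditions: LiN(iPr)2 (1.05 equiv), THF, −78 °C; then 11 (1.2 equiv), −78 °C; AcOH quench at −78 °C, pH 7 buffer
Reagents that add atoms: none
Why: Crossed Claisen-type addition of the lactone enolate (the only acidic site of 22) to the γ-lactone carbonyl of 11, whose tetrahedral lithium hemiketalate should persist at −78 °C and so suppress proton exchange; the two new centres are removed in step 14.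

**Step 14**
Reactants: 24 lactol adduct
Product: 25 (3aS,7R,9aS,E)-7-methyl-3-[(3aS,5R,7aS)-5-methylhexahydro-2H-furo[3,2-b]pyran-2-ylidene]-3,3a,4,5,6,7,9,9a-octahydro-2H-furo[3,2-g]chromen-2-one
Conditions: TsOH·H2O (10 mol %), 4 Å molecular sieves, toluene, 60 °C
Reagents that add atoms: none
Why: Acid-catalysed dehydration of the hemiketal to the vinylogous carbonate is reversible through the oxocarbenium ion, so all lactol isomers should converge on the E alkene, which avoids the C=O/ring-oxygen dipole clash and the allylic strain of the Z form.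

**Step 15**
Reactants: 25 bis-enol ether
Product: 27 cordycicadin C, via alkoxy ozonide 26 (not isolated)
Conditions: O3 (1.0 equiv, Sudan Red 7B end point), CH2Cl2, −78 °C; then Me2S, −78 °C to rt
Reagents that add atoms: ozone, [O-][O+]=O
Why: Ozonolysis should cleave only the electron-rich, unconjugated tetrasubstituted enol ether (the other one is deactivated by the lactone carbonyl), turning its two carbons into the ketone and the ester carbonyl and thereby expanding the fused bicycle to the ten-membered keto-lactone without touching any stereocentre.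

**Compound list**

1 | (R)-2-methyloxirane | C[C@@H]1CO1 | starting material
2 | ethyl propiolate | C#CC(=O)OCC | starting material
3 | lithium acetylide of ethyl propiolate | [Li+].[C-]#CC(=O)OCC | intermediate
4 | ethyl (R)-5-hydroxyhex-2-ynoate | C[C@@H](O)CC#CC(=O)OCC | intermediate
5 | ethyl (R)-5-hydroxyhexanoate | C[C@@H](O)CCCC(=O)OCC | intermediate
6 | ethyl (R)-5-(ethenyloxy)hexanoate | C=CO[C@H](C)CCCC(=O)OCC | intermediate
7 | (R)-5-(ethenyloxy)hexanoic acid | C=CO[C@H](C)CCCC(=O)O | intermediate
8 | 2-{[(5R)-5-(ethenyloxy)hexanoyl]oxy}-1-methylpyridinium iodide | C=CO[C@H](C)CCCC(=O)Oc1cccc[n+]1C.[I-] | intermediate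
9 | (R)-5-(ethenyloxy)hex-1-en-1-one (ketene) | C=CO[C@H](C)CCC=C=O | intermediate
10 | (1S,3R,6S)-3-methyl-2-oxabicyclo[4.2.0]octan-7-one | O=C1C[C@@H]2O[C@H](C)CC[C@H]12 | intermediate
11 | (3aS,5R,7aS)-5-methylhexahydro-2H-furo[3,2-b]pyran-2-one | O=C1C[C@@H]2O[C@H](C)CC[C@@H]2O1 | intermediate
12 | tert-butyl 4-oxobutanoate | CC(C)(C)OC(=O)CCC=O | starting material
13 | but-3-en-2-one | CC(=O)C=C | starting material
14 | tert-butyl (S)-3-formyl-6-oxoheptanoate | CC(C)(C)OC(=O)C[C@@H](C=O)CCC(C)=O | intermediate
15 | tert-butyl (S)-2-(4-oxocyclohex-2-en-1-yl)acetate | CC(C)(C)OC(=O)C[C@H]1C=CC(=O)CC1 | intermediate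
16 | (R)-butane-1,3-diol | C[C@@H](O)CCO | starting material
17 | (R)-4-iodobutan-2-ol | C[C@@H](O)CCI | intermediate
18 | (R)-tert-butyl[(4-iodobutan-2-yl)oxy]dimethylsilane | C[C@@H](O[Si](C)(C)C(C)(C)C)CCI | intermediate
19 | lithium cross-conjugated dienolate of 15 | CC(C)(C)OC(=O)C[C@H]1C=CC([O-])=CC1.[Li+] | intermediate
20 | tert-butyl 2-[(1S,5RS)-5-{(3R)-3-[(tert-butyldimethylsilyl)oxy]butyl}-4-oxocyclohex-2-en-1-yl]acetate | C[C@@H](O[Si](C)(C)C(C)(C)C)CCC1C[C@@H](CC(=O)OC(C)(C)C)C=CC1=O | intermediate
21 | (3aS,7aS)-5-[(3R)-3-hydroxybutyl]hexahydro-1-benzofuran-2,6-dione (mixture at C5) | C[C@@H](O)CCC1C[C@H]2CC(=O)O[C@H]2CC1=O | intermediate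
22 | (3aS,7R,9aS)-7-methyl-3,3a,4,5,6,7,9,9a-octahydro-2H-furo[3,2-g]chromen-2-one | C[C@@H]1CCC2=C(O1)C[C@@H]3OC(=O)C[C@@H]3C2 | intermediate
23 | lithium enolate of lactone 22 | C[C@@H]1CCC2=C(O1)C[C@@H]3OC([O-])=C[C@@H]3C2.[Li+] | intermediate
24 | lactol adduct of 22 and 11 (3-[2-hydroxy-5-methylhexahydrofuro[3,2-b]pyran-2-yl] derivative of 22, mixture at C3 and the hemiketal carbon) | C[C@@H]1CCC=5C[C@H]2C(C3(O)C[C@@H]4O[C@H](C)CC[C@@H]4O3)C(=O)O[C@H]2CC=5O1 | intermediate
25 | (3aS,7R,9aS,E)-7-methyl-3-[(3aS,5R,7aS)-5-methylhexahydro-2H-furo[3,2-b]pyran-2-ylidene]-3,3a,4,5,6,7,9,9a-octahydro-2H-furo[3,2-g]chromen-2-one | C[C@@H]1CCC=5C[C@H]2/C(=C3/C[C@@H]4O[C@H](C)CC[C@@H]4O3)C(=O)O[C@H]2CC=5O1 | intermediate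
26 | alkoxy ozonide of 25 (1,2,4-trioxolane across the former enol ether C=C) | C[C@@H]1CCC56C[C@H]2/C(=C3/C[C@@H]4O[C@H](C)CC[C@@H]4O3)C(=O)O[C@H]2CC(O1)(OO5)O6 | intermediate
27 | cordycicadin C (E alkene; furopyran 3aS,5R,7aS; butyrolactone β and γ carbons S,S; macrolide methyl carbinol R) | C[C@@H]1CCC(=O)C[C@H]2/C(=C3/C[C@@H]4O[C@H](C)CC[C@@H]4O3)C(=O)O[C@H]2CC(=O)O1 | target

**Step count and risks**

Total step count: 15. Longest linear sequence: 9 steps (steps 1–6, then 13–15).

Steps most likely to fail:

Step 5. Dimerisation and oligomerisation of the unstabilised aldoketene, or amine-induced side reactions, may outrun the slower closure to the bicyclo[4.2.0] skeleton. The fallback sets out from ester 6 and uses a keteniminium [2+2] cycloaddition instead. Aminolysis with neat pyrrolidine at 80 °C should give (R)-1-(pyrrolidin-1-yl)-5-(ethenyloxy)hexan-1-one F1. Tf2O and 2,4,6-collidine in 1,2-dichloroethane (0 to 80 °C) would convert it into the keteniminium triflate, which is far more electrophilic than the ketene and cannot dimerise, and the same intramolecular [2+2] should give (1S,3R,6R)-1-(3-methyl-2-oxabicyclo[4.2.0]octan-7-ylidene)pyrrolidinium trifluoromethanesulfonate F2. Hydrolysis with aqueous NaHCO3 comes back to the route at cyclobutanone 10.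

Step 13. Proton transfer from the α-CH2 of lactone 11 to the enolate, followed by β-elimination of the pyran oxygen, and self-condensation of 22 may compete with carbonyl addition. The fallback sets out from lactone 11 and replaces the lactone electrophile by an open-chain acyl donor. Opening with MeNH(OMe)·HCl and Me3Al should give 2-[(2S,3S,6R)-3-hydroxy-6-methyloxan-2-yl]-N-methoxy-N-methylacetamide F3, and TESCl/imidazole its triethylsilyl ether F4. Acylation of two equivalents of the lithium enolate of 22 with F4 (THF, −78 to 0 °C) should give the 3-acyl lactone (3aS,7R,9aS)-7-methyl-3-{2-[(2S,3S,6R)-6-methyl-3-(triethylsilyloxy)oxan-2-yl]acetyl}-3,3a,4,5,6,7,9,9a-octahydro-2H-furo[3,2-g]chromen-2-one F5. TsOH·H2O in toluene at 60 °C then removes the silyl group and cyclodehydrates the γ-hydroxy ketone, coming back to the route at 25.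

Step 15. Over-oxidation may occur, with ozone also attacking the ester-conjugated enol ether, and the peroxidic intermediates may decompose along other paths. The fallback sets out from 25 and separates oxidation from cleavage. OsO4 (catalytic) with N-methylmorpholine N-oxide in acetone/H2O should dihydroxylate only the electron-rich, unconjugated enol ether to the α-hydroxy lactol (4a,8a-dihydroxy-4a,8a-dihydro derivative of 25) F6. Pb(OAc)4 in benzene at rt then cleaves the diol between the two oxygenated carbons to the ketone and the lactone, coming back to the route at target 27.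

**Further compounds**

F1 | step 5 | (R)-1-(pyrrolidin-1-yl)-5-(ethenyloxy)hexan-1-one | C=CO[C@H](C)CCCC(=O)N1CCCC1
F2 | step 5 | (1S,3R,6R)-1-(3-methyl-2-oxabicyclo[4.2.0]octan-7-ylidene)pyrrolidinium trifluoromethanesulfonate | C1CC[N+](C1)=C1C[C@@H]2O[C@H](C)CC[C@H]12.[O-]S(=O)(=O)C(F)(F)F
F3 | step 13 | 2-[(2S,3S,6R)-3-hydroxy-6-methyloxan-2-yl]-N-methoxy-N-methylacetamide | CON(C)C(=O)C[C@@H]1O[C@H](C)CC[C@@H]1O
F4 | step 13 | N-methoxy-N-methyl-2-[(2S,3S,6R)-6-methyl-3-(triethylsilyloxy)oxan-2-yl]acetamide | CON(C)C(=O)C[C@@H]1O[C@H](C)CC[C@@H]1O[Si](CC)(CC)CC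
F5 | step 13 | (3aS,7R,9aS)-7-methyl-3-{2-[(2S,3S,6R)-6-methyl-3-(triethylsilyloxy)oxan-2-yl]acetyl}-3,3a,4,5,6,7,9,9a-octahydro-2H-furo[3,2-g]chromen-2-one (mixture at C3) | C[C@@H]1CCC=5C[C@H]2C(C(=O)C[C@@H]3O[C@H](C)CC[C@@H]3O[Si](CC)(CC)CC)C(=O)O[C@H]2CC=5O1
F6 | step 15 | 4a,8a-dihydroxy-4a,8a-dihydro derivative of 25 (α-hydroxy lactol, mixture at the two new centres) | C[C@@H]1CCC5(O)C[C@H]2/C(=C3/C[C@@H]4O[C@H](C)CC[C@@H]4O3)C(=O)O[C@H]2CC5(O)O1
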